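The runs were computed with constants of no real substance; noise was put on by code.

Slowness let me count by hand: at its last reading, 19 min, the Wednesday's run had made 42.5 mM of target, about half of the 80.0 mM of starting material charged.

| flask | starting material | partner | target | time |
|---|---|---|---|---|
| Wednesday's | 80.0 mM | 120 mM |  |  |
| Thursday's | 32.0 mM | 72.0 mM |  |  |
| Saturday's | 120 mM | 120 mM |  |  |
| Tuesday's | 80.0 mM | 360 mM |  |  |
| Monday's | 80.0 mM | 120 mM | 24.0 mM | 19 min |

- Wednesday's run (time / min: [target] / mM): 0.76: 3.2; 1.4: 5.8; 2.8: 10.7; 5.2: 16.8; 10: 29.1; 19: 42.5
- Thursday's run (time / min: [target] / mM): 0.76: 0.5; 1.4: 2.1; 2.8: 2.9; 5.2: 4.1; 10: 8.5; 19: 12.4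
- Saturday's run (time / min: [target] / mM): 0.76: 3.5; 1.4: 6.6; 2.8: 12.5; 5.2: 20.2; 10: 33.4; 19: 48.4
- Tuesday's run (time / min: [target] / mM): 0.76: 20.6; 1.4: 34.7; 2.8: 54.7; 5.2: 71.8; 10: 79.3; 19: 79.8

(readings scatter by 0.4 mM)

- Overall: starting material + partner -> target.
- Constant volume, constant temperature.
- A reading of a species includes what of it is bound.
- "The second partner" is partner.
- An order is taken over about fifteen percent of the charge, up and down.
- A share of target counts the target that was charged too.

1. the power of [starting material] that the first rate follows, about the charge of the Wednesday's run; measure it at two percent of starting material made into target (one fixed amount of target, the same in the runs compared)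
2. the power of [partner] that the first rate follows, about the charge of the Wednesday's run; measure it at two percent of starting material made into target
3. the Thursday's run starts with 48.0 mM less of starting material and of partner than the Wednesday's run, and with no target. Compared where both hold the same amount of starting material, once fifteen percent of what the Thursday's run was charged with has turned into target, is the Thursday's run faster, slower or alike (within a tenth)?
4. target in the Monday's run at 19 min, as a share of the starting material charged

1. I defined a clearing time τ: the starting material charged, over the first rate read from the early readings. I read that rate to the first reading, but to 2.8 min in the Thursday's run. The ladder ran: Tuesday's run 2.95 min, Wednesday's 19.0 min, Saturday's 26.1 min, Thursday's 30.9 min.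

2. The Tuesday's run stood on the fastest rung. By 19 min it had turned nearly all of its starting material. At that time the Saturday's run had turned 40.3% and the Thursday's run 38.8%.

3. In the Wednesday's run starting material was the limiting reagent. Each target takes one starting material and one partner. So the excess e, partner minus starting material with what is bound of each counted, held through that run at 40.0 mM.

4. The Thursday's run had the same e, 40.0 mM. Its charge was the Wednesday's after 48.0 mM had turned, without the target. The Wednesday's readings stopped short of that point, so I compared rates per starting material left. The Wednesday's last interval read 0.0337 min⁻¹. The Thursday's start read 0.0339 min⁻¹. The Thursday's start held less starting material than the Wednesday's last interval, and its reading of 2.9 mM carried a scatter of 0.4 mM. So alike was my estimate, not a measured match.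

5. The Monday's run had the Wednesday's charge and e, plus 24.0 mM of target. Taking that target as a bystander, I added the Wednesday's 42.5 mM to it and got 83.1%. I reckoned no orders.

6. The forecast gave 0.32, 2.2, alike and 83%, saying “Late-run rates fit this law with no clear product term”.

7. The flask gave 0.48, 1.9, alike and 82.9%.

    starting material + 2 partner → target + partner (27.24 M⁻² min⁻¹)
    starting material + partner ⇌ idle substrate-reagent adduct, settled at all times (9.490 M⁻¹)
    2 starting material ⇌ idle substrate dimer, settled at all times (153.0 M⁻¹)

In the Wednesday's run the step starting material + 2 partner → target + partner ran from the start, beside the idle substrate-reagent adduct and the idle substrate dimer; target reached a quarter of the charge at 6.25 min and half at 17.2 min, while the excess, bound forms counted, stayed at 40.0 mM. The Monday's run began with the same 40.0 mM and ran the same step with its 24.0 mM of target present from the outset, and by 19 min its target, the charged part counted, stood at 82.9% of the starting material charged, which is 42.3 mM of target made.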